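**Retrosynthetic overview**
1. Last disconnection: the two quinone C–OMe bonds. They are made together by a double dehydrogenative C–H methoxylation (trivalent iodine, methoxide) of the unsymmetrical 2,5-bis(indol-3-yl)-1,4-benzoquinone. This C–O bond formation is the key step and a proposed new method.
2. The bis(indolyl)quinone comes from 1,4-benzoquinone by two successive indole Michael additions with re-oxidation: the hindered 2-(2-methylbut-3-en-2-yl)indole first, indole second. The 2,5-pattern follows from the electronic bias of the mono-adduct.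
3. 2-(2-Methylbut-3-en-2-yl)indole comes from indole and 3-methylbuta-1,2-diene (as its 9-BBN prenylborane) by reverse prenylation through 3-chloroindole.
4. Ring order: no ring is built. The two indole bicycles and the quinone ring are bought intact and only substituted.

Assumption: the target is achiral (no stereocentre, no configured double bond, rotation about the indole–quinone bonds taken as free), so no enantiocontrol is needed and the SMILES carry no stereodescriptors.

**Route**

Step 1
Reactants: 1 indole (1H-indole); 2 3-methylbuta-1,2-diene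
Product: 5 2-(2-methylbut-3-en-2-yl)-1H-indole, via B-prenyl-9-BBN 3 (not isolated), via 3-chloroindole 4 (not isolated)
Conditions: 2 (1.5 equiv), 9-BBN (1.4 equiv), THF, 0 °C → rt (gives 3); separately 1, t-BuOCl (1.05 equiv), Et3N (1.2 equiv), THF, −78 °C (gives 4); then solution of 3, −78 °C → rt; H2O work-up
Reagents that add atoms: 9-borabicyclo[3.3.1]nonane (9-BBN), B1C2CCCC1CCC2 (its boron stays only in 3); tert-butyl hypochlorite, CC(C)(C)OCl (its chlorine stays only in 4); no reagent leaves a non-hydrogen atom in 5
Why: Hydroboration of the allene puts boron on the terminal CH2 to give prenylborane 3, and the 3H-tautomer of 4 (3-chloroindolenine) undergoes allylboration of its C=N bond through a six-membered chair transition state with allylic transposition, so the tertiary carbon bonds to C2 and Et3N-assisted loss of HCl re-aromatises the ring (Danishefsky-type reverse prenylation); no stereocentre is formed.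

Step 2
Reactants: 5 2-(2-methylbut-3-en-2-yl)-1H-indole; 6 1,4-benzoquinone
Product: 8 2-[2-(2-methylbut-3-en-2-yl)-1H-indol-3-yl]cyclohexa-2,5-diene-1,4-dione, via hydroquinone adduct 7 (not isolated)
Conditions: 6 (3 equiv), InBr3 (10 mol %), CH2Cl2, rt, slow addition of 5
Reagents that add atoms: none
Why: Lewis-acid-catalysed Friedel–Crafts-type Michael addition of indole C3 to benzoquinone gives hydroquinone 7, which the excess quinone oxidises to 8, while the excess of 6 and the bulk at C2 hold back a second addition.

Step 3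
Reactants: 8 2-[2-(2-methylbut-3-en-2-yl)-1H-indol-3-yl]cyclohexa-2,5-diene-1,4-dione; 1 indole
Product: 10 2-(1H-indol-3-yl)-5-[2-(2-methylbut-3-en-2-yl)-1H-indol-3-yl]cyclohexa-2,5-diene-1,4-dione, via bis-indolyl hydroquinone 9 (not isolated)
Conditions: 1 (2 equiv), InBr3 (10 mol %), CH2Cl2, rt; then DDQ (1.2 equiv), rt
Reagents that add atoms: none
Why: Second indole Michael addition: the indolyl group of 8 donates into the C4 carbonyl, so the enone of the C1 carbonyl is the more electrophilic and indole attacks C5 (para to the first indolyl) to give hydroquinone 9, which DDQ dehydrogenates to the 2,5-bis(indolyl)quinone 10.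

Step 4
Reactants: 10 2-(1H-indol-3-yl)-5-[2-(2-methylbut-3-en-2-yl)-1H-indol-3-yl]cyclohexa-2,5-diene-1,4-dione
Product: 12 2-(1H-indol-3-yl)-3,6-dimethoxy-5-[2-(2-methylbut-3-en-2-yl)-1H-indol-3-yl]cyclohexa-2,5-diene-1,4-dione, via monomethoxyquinone 11 (not isolated)
Conditions: PhI(OAc)2 (2.3 equiv), NaOMe (6 equiv), MeOH–THF (3:1), 3 Å MS, −20 °C → rt, dark
Reagents that add atoms: methanol, CO (delivered as sodium methoxide, C[O-].[Na+])
Why: Proposed new method: dehydrogenative double C–H methoxylation of a bis(indolyl)quinone by trivalent-iodine umpolung — each indole N–H/quinone C=O pair of 10 is a doubly vinylogous amide, so its sodium aza-enolate is iodanated on oxygen by (dimethoxyiodo)benzene (formed in the flask from PhI(OAc)2 and NaOMe), methoxide then attacks the only carbon with enolate character, the quinone C–H alpha to that carbonyl, as PhI departs reductively, and a proton shift from that carbon to nitrogen restores indole and quinone; the less hindered C–H beside the unsubstituted indolyl reacts first (11), the one beside the bulky indolyl second, and the product has no such C–H left; closest known reaction type: Moriarty alpha-oxygenation of ketone enolates and alpha-functionalisation of enaminones with PhI(OAc)2 in basic methanol, so far not applied to the quinone C–H bonds of indolylquinones.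

**Compound list**
1 | 1H-indole | c1ccc2[nH]ccc2c1 | starting material
2 | 3-methylbuta-1,2-diene | C=C=C(C)C | starting material
3 | 9-(3-methylbut-2-en-1-yl)-9-borabicyclo[3.3.1]nonane (B-prenyl-9-BBN) | CC(C)=CCB1C2CCCC1CCC2 | intermediate (not isolated)
4 | 3-chloro-1H-indole (reacts as its 3H-tautomer) | Clc1c[nH]c2ccccc12 | intermediate (not isolated)
5 | 2-(2-methylbut-3-en-2-yl)-1H-indole | C=CC(C)(C)c1cc2ccccc2[nH]1 | intermediate
6 | 1,4-benzoquinone | O=C1C=CC(=O)C=C1 | starting material
7 | 2-[2-(2-methylbut-3-en-2-yl)-1H-indol-3-yl]benzene-1,4-diol | C=CC(C)(C)c1[nH]c2ccccc2c1-c1cc(O)ccc1O | intermediate (not isolated)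
8 | 2-[2-(2-methylbut-3-en-2-yl)-1H-indol-3-yl]cyclohexa-2,5-diene-1,4-dione | C=CC(C)(C)c1[nH]c2ccccc2c1C1=CC(=O)C=CC1=O | intermediate
9 | 2-(1H-indol-3-yl)-5-[2-(2-methylbut-3-en-2-yl)-1H-indol-3-yl]benzene-1,4-diol | C=CC(C)(C)c1[nH]c2ccccc2c1-c1cc(O)c(cc1O)-c1c[nH]c2ccccc12 | intermediate (not isolated)
10 | 2-(1H-indol-3-yl)-5-[2-(2-methylbut-3-en-2-yl)-1H-indol-3-yl]cyclohexa-2,5-diene-1,4-dione | C=CC(C)(C)c1[nH]c2ccccc2c1C1=CC(=O)C(c2c[nH]c3ccccc23)=CC1=O | intermediate
11 | 2-(1H-indol-3-yl)-3-methoxy-5-[2-(2-methylbut-3-en-2-yl)-1H-indol-3-yl]cyclohexa-2,5-diene-1,4-dione | C=CC(C)(C)c1[nH]c2ccccc2c1C1=CC(=O)C(c2c[nH]c3ccccc23)=C(OC)C1=O | intermediate (not isolated)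
12 | 2-(1H-indol-3-yl)-3,6-dimethoxy-5-[2-(2-methylbut-3-en-2-yl)-1H-indol-3-yl]cyclohexa-2,5-diene-1,4-dione | C=CC(C)(C)c1[nH]c2ccccc2c1C1=C(OC)C(=O)C(c2c[nH]c3ccccc23)=C(OC)C1=O | target

**Step count and risks**
Total step count: 4. Longest linear sequence: 4 (1 and 2 → 5 → 8 → 10 → 12).

Most likely to fail, first: step 4, the proposed new method. The dangers are:
- over-oxidation, by a second iodanation that puts methoxide on the already methoxylated carbon or on indole C3;
- reaction of the oxidant at the indole nitrogen;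
- hydrolysis of the vinylogous ester by traces of water;
- a slow second methoxylation beside the bulky indolyl.

The fallback uses known chemistry, sets out from 5 and comes back at 12. Compound 5 is added under conc. H2SO4 catalysis in THF to commercial 2,5-dichloro-1,4-benzoquinone (O=C1C=C(Cl)C(=O)C=C1Cl) to give 2,5-dichloro-3-[2-(2-methylbut-3-en-2-yl)-1H-indol-3-yl]benzene-1,4-diol F1. DDQ oxidises this in the same flask to 2,5-dichloro-3-[2-(2-methylbut-3-en-2-yl)-1H-indol-3-yl]cyclohexa-2,5-diene-1,4-dione F2. Indole 1 in AcOH then adds at the only free quinone position to give 2,5-dichloro-3-(1H-indol-3-yl)-6-[2-(2-methylbut-3-en-2-yl)-1H-indol-3-yl]benzene-1,4-diol F3, and DDQ gives 2,5-dichloro-3-(1H-indol-3-yl)-6-[2-(2-methylbut-3-en-2-yl)-1H-indol-3-yl]cyclohexa-2,5-diene-1,4-dione F4. NaOMe in dry MeOH at reflux replaces both chlorides by addition–elimination (nucleophilic vinylic substitution of a vinylogous acyl chloride). This runs through 2-chloro-6-(1H-indol-3-yl)-5-methoxy-3-[2-(2-methylbut-3-en-2-yl)-1H-indol-3-yl]cyclohexa-2,5-diene-1,4-dione F5 and reaches 12. The C–O bonds are still made last, but from C–Cl bonds whose positions are fixed from the start.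

Second: step 3. The dangers are:
- the twisted, weakly donating indolyl of 8 may give too little bias, so that some 2,6-isomer forms;
- redox exchange between 8 and 9 may stall conversion before DDQ is added;
- DDQ may attack the excess indole.

The fallback inverts the order of the two additions, so that the planar, fully conjugated indolyl sets the regiochemistry and the hindered indole meets a quinone with stronger bias. It sets out from 1 and 6 and comes back at 9. Indole 1 adds to 6 (3 equiv, InBr3 10 mol %, CH2Cl2, rt) to give 2-(1H-indol-3-yl)benzene-1,4-diol F6, which the excess 6 oxidises to 2-(1H-indol-3-yl)cyclohexa-2,5-diene-1,4-dione F7. F7 takes up 5 under conc. H2SO4 catalysis in THF to give 9, and DDQ then gives 10 as in step 3.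

Third: step 1. The dangers are:
- 3-chloroindole 4 is unstable;
- the allylboration of its 3H-tautomer may be slow;
- N-allylated or C3-allylated by-products may form.

The fallback builds the indole ring instead of substituting it. It sets out from 3 (made from 2 as in step 1) and comes back at 5. Borane 3 reacts with acetaldehyde (CC=O) in THF at −78 °C → rt, followed by aqueous work-up, to give racemic 3,3-dimethylpent-4-en-2-ol F8 (carbonyl allylboration with allylic transposition). Dess–Martin periodinane in CH2Cl2 gives 3,3-dimethylpent-4-en-2-one F9. Phenylhydrazine (NNc1ccccc1) in EtOH with a little AcOH gives 3,3-dimethylpent-4-en-2-one phenylhydrazone F10. ZnCl2 in AcOH at 100 °C brings about the Fischer indole synthesis: a [3,3]-shift, then C–N ring closure with loss of ammonia. Only the methyl group can enolise, so the product is the 2-substituted indole 5.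

**Further compounds**
F1 | step 4 | 2,5-dichloro-3-[2-(2-methylbut-3-en-2-yl)-1H-indol-3-yl]benzene-1,4-diol | C=CC(C)(C)c1[nH]c2ccccc2c1-c1c(Cl)c(O)cc(Cl)c1O
F2 | step 4 | 2,5-dichloro-3-[2-(2-methylbut-3-en-2-yl)-1H-indol-3-yl]cyclohexa-2,5-diene-1,4-dione | C=CC(C)(C)c1[nH]c2ccccc2c1C1=C(Cl)C(=O)C=C(Cl)C1=O
F3 | step 4 | 2,5-dichloro-3-(1H-indol-3-yl)-6-[2-(2-methylbut-3-en-2-yl)-1H-indol-3-yl]benzene-1,4-diol | C=CC(C)(C)c1[nH]c2ccccc2c1-c1c(Cl)c(O)c(c(Cl)c1O)-c1c[nH]c2ccccc12
F4 | step 4 | 2,5-dichloro-3-(1H-indol-3-yl)-6-[2-(2-methylbut-3-en-2-yl)-1H-indol-3-yl]cyclohexa-2,5-diene-1,4-dione | C=CC(C)(C)c1[nH]c2ccccc2c1C1=C(Cl)C(=O)C(c2c[nH]c3ccccc23)=C(Cl)C1=O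
F5 | step 4 | 2-chloro-6-(1H-indol-3-yl)-5-methoxy-3-[2-(2-methylbut-3-en-2-yl)-1H-indol-3-yl]cyclohexa-2,5-diene-1,4-dione | C=CC(C)(C)c1[nH]c2ccccc2c1C1=C(Cl)C(=O)C(c2c[nH]c3ccccc23)=C(OC)C1=O
F6 | step 3 | 2-(1H-indol-3-yl)benzene-1,4-diol | Oc1ccc(O)c(c1)-c1c[nH]c2ccccc12
F7 | step 3 | 2-(1H-indol-3-yl)cyclohexa-2,5-diene-1,4-dione | O=C1C=CC(=O)C(=C1)c1c[nH]c2ccccc12
F8 | step 1 | 3,3-dimethylpent-4-en-2-ol (racemic) | CC(O)C(C)(C)C=C
F9 | step 1 | 3,3-dimethylpent-4-en-2-one | CC(=O)C(C)(C)C=C
F10 | step 1 | 3,3-dimethylpent-4-en-2-one phenylhydrazone | C=CC(C)(C)C(C)=NNc1ccccc1
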